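Retrosynthetic cuts, in order: the C4–O–CH3 and ArO–Si bonds; C3–C(=O)Ar; C1'–C2' of the geranyl chain (back to a C7 exocyclic methylene, then a C7 ketone and a C7 carbinol); C1–prenyl; the C2 oxygen; the C1–C8 bond of ring B; last, the two C5–CH2 bonds.
Enabling feature: in ring B the gem-dimethyl carbon C8 lies next to C7 and is tied to C5 through C6. C6–C7–C8 is therefore an epoxidised prenyl group on C5 with C8 as its tertiary end. C9 and C1 are the oxygenated and the nucleophilic carbon of an enol ether, so ring A (C1–C5 plus C9) maps onto a prochiral 6,6-disubstituted 1,5-dimethoxycyclohexa-1,4-diene.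
Forward order: ring A comes from Birch reduction of 1,3-dimethoxybenzene. C5 is alkylated twice (prenyl, then epoxyprenyl) and ring B closes through the C1–C8 bond. The cage is then dressed in the order C2=O, C1 prenyl, C7 methylene, geranyl, C3 aroyl.
Stereochemistry: the only external source is the Sharpless epoxidation of prenol. Its oxirane carbon (later C7) picks one of the two diastereotopic enol ethers, which fixes C5 and C1, and is then erased. C7 is reset by exo-face hydroboration, which turns the side chain endo. The E alkene comes from a syn carboalumination.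

Key step: step 6

Remark on numbering: all bicycles carry the numbering C1 (bridgehead next to C8), C2–C4 (ring A), C5 (other bridgehead), C6–C8 (ring B), C9 (bridge). Endo means pointing under ring A towards C3 and exo means the opposite face. Prenyl is 3-methylbut-2-enyl.
Assumption: the enolised β-triketone of the target interconverts freely between its enol tautomers and is drawn as the C4 enol. In that form it is (1S,5S,7S) with the geranyl group endo.

Step 1
Reactants: 1 1,3-dimethoxybenzene
Product: 2 1,5-dimethoxycyclohexa-1,4-diene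
Conditions: Li, NH3 (l), t-BuOH, THF, −78 to −33 °C
Reagents that add atoms: none
Why: In this Birch reduction both donor methoxy groups stay on the surviving double bonds, so the unconjugated 1,4-diene forms with one CH2 flanked by the two enol ether carbons.

Step 2
Reactants: 2 1,5-dimethoxycyclohexa-1,4-diene; 3 prenyl bromide (1-bromo-3-methylbut-2-ene)
Product: 5 1,5-dimethoxy-6-(3-methylbut-2-enyl)cyclohexa-1,4-diene, via 6-lithiated diene 4 (not isolated)
Conditions: t-BuLi, THF, −78 °C; then 3, −78 °C to rt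
Reagents that add atoms: none
Why: The CH2 between the two oxygenated carbons is the most acidic site because its pentadienyl anion keeps the charge off those carbons, and such cyclohexadienyl anions undergo SN2 alkylation at the central carbon with allylic bromides.

Step 3
Reactants: 6 3-methylbut-2-en-1-ol (prenol)
Product: 7 [(2R)-3,3-dimethyloxiran-2-yl]methanol
Conditions: Ti(OiPr)4 (5 mol %), D-(−)-diisopropyl tartrate (7 mol %), t-BuOOH, 4 Å MS, CH2Cl2, −20 °C; non-aqueous work-up
Reagents that add atoms: tert-butyl hydroperoxide, CC(C)(C)OO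
Why: In the Katsuki–Sharpless asymmetric epoxidation of a primary allylic alcohol the D-(−)-tartrate catalyst gives the 2R epoxy alcohol (the L-(+)-ester gives 2S), and this carbon is the later C7.

Step 4
Reactants: 7 [(2R)-3,3-dimethyloxiran-2-yl]methanol
Product: 8 [(2R)-3,3-dimethyloxiran-2-yl]methyl trifluoromethanesulfonate
Conditions: Tf2O, 2,6-lutidine, CH2Cl2, −78 °C; cold work-up, used at once
Reagents that add atoms: trifluoromethanesulfonic anhydride, O=S(=O)(OS(=O)(=O)C(F)(F)F)C(F)(F)F
Why: O-sulfonylation of a primary alcohol with a hindered base at low temperature leaves the oxirane and its stereocentre alone and supplies a leaving group reactive enough for a hindered carbanion at −78 °C.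

Step 5
Reactants: 5 1,5-dimethoxy-6-(3-methylbut-2-enyl)cyclohexa-1,4-diene; 8 [(2R)-3,3-dimethyloxiran-2-yl]methyl trifluoromethanesulfonate
Product: 10 6-{[(2R)-3,3-dimethyloxiran-2-yl]methyl}-1,5-dimethoxy-6-(3-methylbut-2-enyl)cyclohexa-1,4-diene, via 6-lithiated prenyl diene 9 (not isolated)
Conditions: s-BuLi, THF, −78 to −30 °C; then 8, −78 °C
Reagents that add atoms: none
Why: Removing the remaining doubly allylic C6–H regenerates the same pentadienyl anion, which displaces the primary triflate (SN2) at its central carbon faster than it could open the oxirane, and this builds the prochiral quaternary carbon (later C5) without touching the oxirane stereocentre.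

Step 6
Reactants: 10 6-{[(2R)-3,3-dimethyloxiran-2-yl]methyl}-1,5-dimethoxy-6-(3-methylbut-2-enyl)cyclohexa-1,4-diene
Product: 12 (1S,5S,7R)-7-hydroxy-4-methoxy-8,8-dimethyl-5-(3-methylbut-2-enyl)bicyclo[3.3.1]non-3-en-9-one (7-exo alcohol), via bridged methyl ketal 11 (not isolated)
Conditions: TMSOTf (0.3 equiv), 2,6-lutidine (0.5 equiv), CH2Cl2, −78 °C; then Me2BBr (2 equiv), −78 °C; aq NaHCO3
Reagents that add atoms: none
Why: TMSOTf silylates the oxirane oxygen, the C8–O bond stretches towards the tertiary cation, and the β-carbon of one methyl enol ether (C1) attacks C8 anti to the departing oxygen, leaving a C9 methyl oxocarbenium ion and a C7 silyl ether. This is the epoxide-initiated cation–olefin cyclisation known for 6,6-disubstituted 1,5-dimethoxycyclohexa-1,4-dienes, and ring B (C1–C8–C7–C6–C5–C9) closes 6-endo-tet at the oxirane, preferred over 5-exo attack at secondary C7 because the charge builds up on the gem-dimethyl carbon. Collinear backside attack is possible only in a chair whose surviving C7–O bond is equatorial (anti to the new C1–C8 bond), and the (R)-oxirane carbon allows that chair for just one of the two diastereotopic enol ethers, so C7 controls both new stereocentres, C5 (S) and C1 (S), and ends up as the exo carbinol. After a chair-to-boat flip the C7 silyloxy group captures the C9 cation and releases the silyl cation, so the Lewis acid turns over and ketal 11 rests in the flask. Me2BBr, a standard reagent for ketal cleavage at −78 °C, can ionise 11 only at the C9–O7 bond because loss of methoxide would need a bridgehead C9=O+ bond, and bromide then takes the methyl group off the reopened oxocarbenium ion to give the C9 ketone and a C7 borinate that hydrolyses on work-up. The step needs group, site and chemoselectivity: the electron-rich enol ethers outrun the prenyl alkene as nucleophiles, low temperature and the hindered base hold back proton loss to the allylic alcohol, and the buffered medium spares the spectator C3=C4 enol ether, a weaker Lewis base than the ketal oxygens.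

Step 7
Reactants: 12 (1S,5S,7R)-7-hydroxy-4-methoxy-8,8-dimethyl-5-prenylbicyclo[3.3.1]non-3-en-9-one
Product: 13 (1S,5S,7R)-4-methoxy-8,8-dimethyl-5-prenyl-7-(triethylsilyloxy)bicyclo[3.3.1]non-3-en-9-one
Conditions: TESOTf, 2,6-lutidine, CH2Cl2, −78 to 0 °C
Reagents that add atoms: triethylsilyl trifluoromethanesulfonate, CC[Si](CC)(CC)OS(=O)(=O)C(F)(F)F
Why: Silyl triflate with lutidine silylates even a secondary alcohol beside a quaternary carbon, its basic medium spares the enol ether, and the mask is needed because a free C7 alkoxide would add across ring B to C9 and shut down the bridgehead lithiation of step 9.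

Step 8
Reactants: 13 (1S,5S,7R)-4-methoxy-8,8-dimethyl-5-prenyl-7-(triethylsilyloxy)bicyclo[3.3.1]non-3-en-9-one
Product: 14 (1R,5S,7R)-4-methoxy-8,8-dimethyl-5-prenyl-7-(triethylsilyloxy)bicyclo[3.3.1]non-3-ene-2,9-dione
Conditions: PhI(OAc)2, t-BuOOH, K2CO3, EtOAc, −20 °C
Reagents that add atoms: tert-butyl hydroperoxide, CC(C)(C)OO
Why: In this radical allylic C–H oxidation (tert-butylperoxy radical, allylic peroxide, Kornblum–DeLaMare-type collapse) the C2–H bonds are the weakest because the allyl radical is stabilised by the C4 methoxy group, and the step is placed here so that only one prenyl group competes.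

Step 9
Reactants: 14 (1R,5S,7R)-4-methoxy-8,8-dimethyl-5-prenyl-7-(triethylsilyloxy)bicyclo[3.3.1]non-3-ene-2,9-dione; 3 prenyl bromide
Product: 16 (1R,5S,7R)-4-methoxy-8,8-dimethyl-1,5-diprenyl-7-(triethylsilyloxy)bicyclo[3.3.1]non-3-ene-2,9-dione, via bridgehead organolithium 15 (not isolated)
Conditions: LDA, THF, −78 °C; then 3, −78 °C to rt
Reagents that add atoms: none
Why: Bridgehead lithiation–alkylation is established for enol ethers of bicyclo[3.3.1]nonane-2,4,9-triones, C1–H is acidified by both flanking carbonyl groups, and the pyramidal carbanion cannot invert inside the cage, so SN2 prenylation keeps the C1 configuration set in step 6.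

Step 10
Reactants: 16 (1R,5S,7R)-4-methoxy-8,8-dimethyl-1,5-diprenyl-7-(triethylsilyloxy)bicyclo[3.3.1]non-3-ene-2,9-dione
Product: 17 (1R,5S,7R)-7-hydroxy-4-methoxy-8,8-dimethyl-1,5-diprenylbicyclo[3.3.1]non-3-ene-2,9-dione
Conditions: HF·pyridine, THF, 0 °C to rt
Reagents that add atoms: none
Why: Fluoride-driven Si–O cleavage in a mildly acidic medium leaves the vinylogous ester, the non-enolisable β-diketone and the prenyl groups untouched.

Step 11
Reactants: 17 (1R,5S,7R)-7-hydroxy-4-methoxy-8,8-dimethyl-1,5-diprenylbicyclo[3.3.1]non-3-ene-2,9-dione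
Product: 18 (1R,5S)-4-methoxy-8,8-dimethyl-1,5-diprenylbicyclo[3.3.1]non-3-ene-2,7,9-trione
Conditions: Dess–Martin periodinane, CH2Cl2, rt
Reagents that add atoms: none
Why: The Dess–Martin oxidation handles hindered secondary alcohols in the presence of trisubstituted alkenes and deliberately erases the relay stereocentre C7 once it has done its work.

Step 12
Reactants: 18 (1R,5S)-4-methoxy-8,8-dimethyl-1,5-diprenylbicyclo[3.3.1]non-3-ene-2,7,9-trione
Product: 19 (1R,5S)-4-methoxy-8,8-dimethyl-7-methylidene-1,5-diprenylbicyclo[3.3.1]non-3-ene-2,9-dione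
Conditions: Ph3PCH3Br, KHMDS, toluene, 0 °C; then 18, 0 to 60 °C
Reagents that add atoms: methyltriphenylphosphonium bromide, C[P+](c1ccccc1)(c1ccccc1)c1ccccc1.[Br-]
Why: In this Wittig methylenation C7 is the only carbonyl open to the ylide, since C9 now lies between two quaternary bridgeheads and C2 is a vinylogous ester carbonyl next to quaternary C1, and excess ylide with gentle warming is the usual answer to an α-quaternary enolisable ketone.

Step 13
Reactants: 20 5-bromo-2-methylpent-2-ene
Product: 21 6-methylhept-5-en-1-yne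
Conditions: LiC≡CH·H2NCH2CH2NH2, DMSO, rt
Reagents that add atoms: lithium acetylide–ethylenediamine complex, [Li]C#C.NCCN
Why: SN2 alkynylation of a primary bromide by lithium acetylide–ethylenediamine in DMSO is a standard terminal alkyne synthesis.

Step 14
Reactants: 21 6-methylhept-5-en-1-yne
Product: 23 (1E)-1-iodo-2,6-dimethylhepta-1,5-diene, via (E)-alkenyldimethylalane 22 (not isolated)
Conditions: AlMe3, Cp2ZrCl2 (0.25 equiv), CH2Cl2, 0 °C to rt; then I2, THF, −30 °C
Reagents that add atoms: trimethylaluminium, C[Al](C)C; iodine, II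
Why: The Negishi zirconium-catalysed carboalumination adds methyl and aluminium syn with the metal on the terminal carbon, and iodinolysis with retention gives the E vinyl iodide that carries the geometry of the geranyl C2'=C3' alkene.

Step 15
Reactants: 19 (1R,5S)-4-methoxy-8,8-dimethyl-7-methylidene-1,5-diprenylbicyclo[3.3.1]non-3-ene-2,9-dione; 23 (1E)-1-iodo-2,6-dimethylhepta-1,5-diene
Product: 25 (1R,5S,7S)-7-[(2E)-3,7-dimethylocta-2,6-dienyl]-4-methoxy-8,8-dimethyl-1,5-diprenylbicyclo[3.3.1]non-3-ene-2,9-dione (7-endo geranyl), via B-alkyl-9-BBN borane 24 (not isolated)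
Conditions: 9-BBN-H, THF, rt; then 23, Pd(dppf)Cl2 (5 mol %), AsPh3, Cs2CO3, DMF/H2O, rt
Reagents that add atoms: none
Why: 9-BBN prefers the 1,1-disubstituted alkene to the trisubstituted prenyl alkenes and puts boron on the CH2, ring A (C2–C3–C4) roofs the endo face of C7 so hydrogen arrives from the exo face and the CH2B arm is forced endo (7S), and the B-alkyl Suzuki–Miyaura coupling then joins it to 23 with retention of the alkene geometry.

Step 16
Reactants: 26 3-hydroxybenzoic acid
Product: 27 tert-butyldimethylsilyl 3-(tert-butyldimethylsilyloxy)benzoate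
Conditions: TBSCl (2.3 equiv), imidazole, DMF, rt
Reagents that add atoms: tert-butyldimethylsilyl chloride, CC(C)(C)[Si](C)(C)Cl
Why: Imidazole-promoted silylation caps the phenol and the acid in one standard operation.

Step 17
Reactants: 27 tert-butyldimethylsilyl 3-(tert-butyldimethylsilyloxy)benzoate
Product: 28 3-(tert-butyldimethylsilyloxy)benzoyl chloride
Conditions: (COCl)2, DMF (cat.), CH2Cl2, 0 °C to rt
Reagents that add atoms: oxalyl chloride, O=C(Cl)C(=O)Cl
Why: Silyl esters react with the Vilsmeier-type chloroiminium species from oxalyl chloride and DMF to give acid chlorides under neutral conditions, so no HCl appears that could strip the aryl silyl ether.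

Step 18
Reactants: 25 (1R,5S,7S)-7-geranyl-4-methoxy-8,8-dimethyl-1,5-diprenylbicyclo[3.3.1]non-3-ene-2,9-dione; 28 3-(tert-butyldimethylsilyloxy)benzoyl chloride
Product: 30 (1S,5S,7S)-3-[3-(tert-butyldimethylsilyloxy)benzoyl]-7-geranyl-4-methoxy-8,8-dimethyl-1,5-diprenylbicyclo[3.3.1]non-3-ene-2,9-dione, via C3 vinyllithium 29 (not isolated)
Conditions: LiTMP, THF, −78 °C; then 28, −78 °C
Reagents that add atoms: none
Why: Vinylic lithiation of the β-methoxy enone at C3, the only acidic C–H left and one stabilised by the neighbouring carbonyl and methoxy oxygens, followed by C-acylation with an acid chloride is the established way to aroylate C3 of this ring system.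

Step 19
Reactants: 30 (1S,5S,7S)-3-[3-(tert-butyldimethylsilyloxy)benzoyl]-7-geranyl-4-methoxy-8,8-dimethyl-1,5-diprenylbicyclo[3.3.1]non-3-ene-2,9-dione
Product: 31 (1S,5S,7S)-7-[(2E)-3,7-dimethylocta-2,6-dienyl]-4-hydroxy-3-(3-hydroxybenzoyl)-8,8-dimethyl-1,5-bis(3-methylbut-2-enyl)bicyclo[3.3.1]non-3-ene-2,9-dione (CNP0290731.1)
Conditions: LiOH, dioxane/H2O, 90 °C; then 1 M HCl
Reagents that add atoms: lithium hydroxide, [Li+].[OH-]
Why: Hydroxide adds to C4 of the doubly activated enol ether and expels methoxide (vinylogous saponification), the same medium cleaves the base-labile aryl silyl ether, the delocalised triketonate resists retro-Claisen cleavage until acidification, and no stereocentre bears an exchangeable hydrogen.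

Compound list
1 | 1,3-dimethoxybenzene | COc1cccc(OC)c1 | starting material
2 | 1,5-dimethoxycyclohexa-1,4-diene | COC1=CCC=C(OC)C1 | intermediate
3 | prenyl bromide (1-bromo-3-methylbut-2-ene) | CC(C)=CCBr | starting material
4 | 6-lithio-1,5-dimethoxycyclohexa-1,4-diene | COC1=CCC=C(OC)C1[Li] | intermediate
5 | 1,5-dimethoxy-6-(3-methylbut-2-enyl)cyclohexa-1,4-diene | COC1=CCC=C(OC)C1CC=C(C)C | intermediate
6 | 3-methylbut-2-en-1-ol | CC(C)=CCO | starting material
7 | [(2R)-3,3-dimethyloxiran-2-yl]methanol | OC[C@H]1OC1(C)C | intermediate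
8 | [(2R)-3,3-dimethyloxiran-2-yl]methyl trifluoromethanesulfonate | O=S(=O)(OC[C@H]1OC1(C)C)C(F)(F)F | intermediate
9 | 6-lithio-1,5-dimethoxy-6-(3-methylbut-2-enyl)cyclohexa-1,4-diene | COC1=CCC=C(OC)C1([Li])CC=C(C)C | intermediate
10 | 6-{[(2R)-3,3-dimethyloxiran-2-yl]methyl}-1,5-dimethoxy-6-(3-methylbut-2-enyl)cyclohexa-1,4-diene | COC1=CCC=C(OC)C1(CC=C(C)C)C[C@H]2OC2(C)C | intermediate
11 | (1S,5S,7R,9R)-7,9-epoxy-4,9-dimethoxy-8,8-dimethyl-5-prenylbicyclo[3.3.1]non-3-ene (bridged methyl ketal) | O3[C@@H]1C[C@]2(CC=C(C)C)[C@@]3(OC)[C@@H](CC=C2OC)C1(C)C | intermediate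
12 | (1S,5S,7R)-7-hydroxy-4-methoxy-8,8-dimethyl-5-prenylbicyclo[3.3.1]non-3-en-9-one (7-exo OH) | O[C@@H]1C[C@]2(CC=C(C)C)C(=O)[C@@H](CC=C2OC)C1(C)C | intermediate
13 | (1S,5S,7R)-4-methoxy-8,8-dimethyl-5-prenyl-7-(triethylsilyloxy)bicyclo[3.3.1]non-3-en-9-one | CC[Si](CC)(CC)O[C@@H]1C[C@]2(CC=C(C)C)C(=O)[C@@H](CC=C2OC)C1(C)C | intermediate
14 | (1R,5S,7R)-4-methoxy-8,8-dimethyl-5-prenyl-7-(triethylsilyloxy)bicyclo[3.3.1]non-3-ene-2,9-dione | CC[Si](CC)(CC)O[C@@H]1C[C@]2(CC=C(C)C)C(=O)[C@@H](C(=O)C=C2OC)C1(C)C | intermediate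
15 | 1-lithio derivative of 14 (bridgehead organolithium) | CC[Si](CC)(CC)O[C@@H]1C[C@]2(CC=C(C)C)C(=O)[C@@]([Li])(C(=O)C=C2OC)C1(C)C | intermediate
16 | (1R,5S,7R)-4-methoxy-8,8-dimethyl-1,5-diprenyl-7-(triethylsilyloxy)bicyclo[3.3.1]non-3-ene-2,9-dione | CC[Si](CC)(CC)O[C@@H]1C[C@]2(CC=C(C)C)C(=O)[C@@](CC=C(C)C)(C(=O)C=C2OC)C1(C)C | intermediate
17 | (1R,5S,7R)-7-hydroxy-4-methoxy-8,8-dimethyl-1,5-diprenylbicyclo[3.3.1]non-3-ene-2,9-dione | O[C@@H]1C[C@]2(CC=C(C)C)C(=O)[C@@](CC=C(C)C)(C(=O)C=C2OC)C1(C)C | intermediate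
18 | (1R,5S)-4-methoxy-8,8-dimethyl-1,5-diprenylbicyclo[3.3.1]non-3-ene-2,7,9-trione | O=C1C[C@]2(CC=C(C)C)C(=O)[C@@](CC=C(C)C)(C(=O)C=C2OC)C1(C)C | intermediate
19 | (1R,5S)-4-methoxy-8,8-dimethyl-7-methylidene-1,5-diprenylbicyclo[3.3.1]non-3-ene-2,9-dione | C=C1C[C@]2(CC=C(C)C)C(=O)[C@@](CC=C(C)C)(C(=O)C=C2OC)C1(C)C | intermediate
20 | 5-bromo-2-methylpent-2-ene | CC(C)=CCCBr | starting material
21 | 6-methylhept-5-en-1-yne | CC(C)=CCCC#C | intermediate
22 | [(1E)-2,6-dimethylhepta-1,5-dienyl]dimethylalane | CC(C)=CCC/C(C)=C/[Al](C)C | intermediate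
23 | (1E)-1-iodo-2,6-dimethylhepta-1,5-diene | CC(C)=CCC/C(C)=C/I | intermediate
24 | (1R,5S,7S)-7-[(9-borabicyclo[3.3.1]nonan-9-yl)methyl]-4-methoxy-8,8-dimethyl-1,5-diprenylbicyclo[3.3.1]non-3-ene-2,9-dione (7-endo) | C1CCC2CCCC1B2C[C@H]3C[C@]4(CC=C(C)C)C(=O)[C@@](CC=C(C)C)(C(=O)C=C4OC)C3(C)C | intermediate
25 | (1R,5S,7S)-7-[(2E)-3,7-dimethylocta-2,6-dienyl]-4-methoxy-8,8-dimethyl-1,5-diprenylbicyclo[3.3.1]non-3-ene-2,9-dione | CC(C)=CCC/C(C)=C/C[C@H]1C[C@]2(CC=C(C)C)C(=O)[C@@](CC=C(C)C)(C(=O)C=C2OC)C1(C)C | intermediate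
26 | 3-hydroxybenzoic acid | OC(=O)c1cccc(O)c1 | starting material
27 | tert-butyldimethylsilyl 3-(tert-butyldimethylsilyloxy)benzoate | CC(C)(C)[Si](C)(C)OC(=O)c1cccc(O[Si](C)(C)C(C)(C)C)c1 | intermediate
28 | 3-(tert-butyldimethylsilyloxy)benzoyl chloride | ClC(=O)c1cccc(O[Si](C)(C)C(C)(C)C)c1 | intermediate
29 | 3-lithio derivative of 25 (C3 vinyllithium) | CC(C)=CCC/C(C)=C/C[C@H]1C[C@]2(CC=C(C)C)C(=O)[C@@](CC=C(C)C)(C(=O)C([Li])=C2OC)C1(C)C | intermediate
30 | (1S,5S,7S)-3-[3-(tert-butyldimethylsilyloxy)benzoyl]-7-[(2E)-3,7-dimethylocta-2,6-dienyl]-4-methoxy-8,8-dimethyl-1,5-diprenylbicyclo[3.3.1]non-3-ene-2,9-dione | CC(C)=CCC/C(C)=C/C[C@H]1C[C@]2(CC=C(C)C)C(=O)[C@@](CC=C(C)C)(C(=O)C(C(=O)c3cccc(O[Si](C)(C)C(C)(C)C)c3)=C2OC)C1(C)C | intermediate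
31 | (1S,5S,7S)-7-[(2E)-3,7-dimethylocta-2,6-dienyl]-4-hydroxy-3-(3-hydroxybenzoyl)-8,8-dimethyl-1,5-bis(3-methylbut-2-enyl)bicyclo[3.3.1]non-3-ene-2,9-dione | CC(C)=CCC/C(C)=C/C[C@H]1C[C@]2(CC=C(C)C)C(=O)[C@@](CC=C(C)C)(C(=O)C(C(=O)c3cccc(O)c3)=C2O)C1(C)C | target

Total step count: 19.
Longest linear sequence: 13 steps (1, 2, 5, 6, 7, 8, 9, 10, 11, 12, 15, 18, 19).

Steps most likely to fail

**Step 6.** The C1–C8 closure itself is well grounded. The weak point is the in-flask opening of the ketal. The spectator C3=C4 enol ether may be lost there by protonation or boron-assisted demethylation, or the opening may stall because the base ties up the borane.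
- The fallback sets out from 10 and comes back at 14.
- Only the TMSOTf stage is run and bridged ketal 11 is isolated, so that C7–O and C9 protect each other.
- Compound 11 is oxidised at C2 (PhI(OAc)2, t-BuOOH, K2CO3) to (1R,5S,7R,9R)-7,9-epoxy-4,9-dimethoxy-8,8-dimethyl-5-prenylbicyclo[3.3.1]non-3-en-2-one F1, in which the fragile enol ether has become a robust vinylogous ester.
- Me2BBr at −78 °C then opens the ketal to (1R,5S,7R)-7-hydroxy-4-methoxy-8,8-dimethyl-5-prenylbicyclo[3.3.1]non-3-ene-2,9-dione F2.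
- TESOTf with 2,6-lutidine converts F2 into 14.

**Step 12.** Addition of the bulky ylide to a carbonyl beside quaternary C8 may be slow, since only the exo face is open to it. Enolisation towards C6 could then consume the ylide.
- The fallback sets out from 18 and comes back at 19.
- The small, non-basic organocerium reagent from Me3SiCH2Li and CeCl3 (THF, −78 °C) is added from the exo face. This gives (1R,5S,7S)-7-hydroxy-4-methoxy-8,8-dimethyl-1,5-diprenyl-7-[(trimethylsilyl)methyl]bicyclo[3.3.1]non-3-ene-2,9-dione F3.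
- HF·pyridine then triggers the acidic Peterson elimination of F3 to 19.
- This replaces a concerted cycloaddition with a stepwise addition and elimination.

**Step 15.** Hydroboration next to C8 may be slow enough for the prenyl alkenes to compete. Transmetalation of the congested endo B-alkyl group may lag behind protodeboronation.
- The fallback sets out from 19 and comes back at 25. It separates the stereodefining step from the C–C coupling.
- Borane 24 is oxidised with NaBO3 to (1R,5S,7S)-7-(hydroxymethyl)-4-methoxy-8,8-dimethyl-1,5-diprenylbicyclo[3.3.1]non-3-ene-2,9-dione F4. Regio- and stereoisomers can be removed at this stage.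
- An Appel reaction (I2, PPh3, imidazole) gives (1R,5S,7S)-7-(iodomethyl)-4-methoxy-8,8-dimethyl-1,5-diprenylbicyclo[3.3.1]non-3-ene-2,9-dione F5.
- Zinc insertion (Zn, LiCl, THF) gives the ketone-tolerant alkylzinc iodide of the same skeleton F6.
- A Negishi coupling of F6 with 23 (Pd(dppf)Cl2, THF) delivers 25.

Further compounds
F1 | step 6 | (1R,5S,7R,9R)-7,9-epoxy-4,9-dimethoxy-8,8-dimethyl-5-prenylbicyclo[3.3.1]non-3-en-2-one | O3[C@@H]1C[C@]2(CC=C(C)C)[C@@]3(OC)[C@@H](C(=O)C=C2OC)C1(C)C
F2 | step 6 | (1R,5S,7R)-7-hydroxy-4-methoxy-8,8-dimethyl-5-prenylbicyclo[3.3.1]non-3-ene-2,9-dione | O[C@@H]1C[C@]2(CC=C(C)C)C(=O)[C@@H](C(=O)C=C2OC)C1(C)C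
F3 | step 12 | (1R,5S,7S)-7-hydroxy-4-methoxy-8,8-dimethyl-1,5-diprenyl-7-[(trimethylsilyl)methyl]bicyclo[3.3.1]non-3-ene-2,9-dione | C[Si](C)(C)C[C@]1(O)C[C@]2(CC=C(C)C)C(=O)[C@@](CC=C(C)C)(C(=O)C=C2OC)C1(C)C
F4 | step 15 | (1R,5S,7S)-7-(hydroxymethyl)-4-methoxy-8,8-dimethyl-1,5-diprenylbicyclo[3.3.1]non-3-ene-2,9-dione | OC[C@H]1C[C@]2(CC=C(C)C)C(=O)[C@@](CC=C(C)C)(C(=O)C=C2OC)C1(C)C
F5 | step 15 | (1R,5S,7S)-7-(iodomethyl)-4-methoxy-8,8-dimethyl-1,5-diprenylbicyclo[3.3.1]non-3-ene-2,9-dione | IC[C@H]1C[C@]2(CC=C(C)C)C(=O)[C@@](CC=C(C)C)(C(=O)C=C2OC)C1(C)C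
F6 | step 15 | {[(1R,5S,7S)-4-methoxy-8,8-dimethyl-2,9-dioxo-1,5-diprenylbicyclo[3.3.1]non-3-en-7-yl]methyl}zinc iodide | I[Zn]C[C@H]1C[C@]2(CC=C(C)C)C(=O)[C@@](CC=C(C)C)(C(=O)C=C2OC)C1(C)C
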